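**Plan**

1. Retrosynthetic cuts, in order: the two O–Si bonds; C8–C9 (vinyl of ring C to butenolide ring B, Stille); C11=C12 (ylidene of ring B, vinylogous aldol–elimination); C6'–C7' (ring A to the alkyne, Sonogashira); C7'≡C8' (one-carbon homologation of a formyl group); and, together, C9'=C10' and C13=C14 (double Wittig).
2. Enabling feature: from alkyne carbon C8' to ylidene carbon C12 the chain (methyl on C9' and on C13, six CH carbons between them) is a symmetric 2,9-dimethyldeca-2,4,6,8-tetraene lying between ring A (the hydroxycyclohexene) and ring B (the butenolide), so both of its ends can be formyl groups of one dial.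
3. Forward: muconaldehyde and two ylides give the dial; one formyl group is turned into the alkyne and coupled to the ring A enol triflate; the other is condensed with 3-bromofuran-2(5H)-one, which brings ring B in preformed; ring C (the epoxycyclohexane) is attached last as a vinylstannane and both silyl ethers are removed. No ring closes on the chain.
4. Stereochemistry: C3' and C3 both come from one asymmetric transfer hydrogenation of ketoisophorone (one enol triflate feeds rings A and C); C5/C6 come from a Sharpless epoxidation; the E alkenes come from the stabilised ylide and a chromium-mediated olefination; the Z ylidene comes from a thermodynamically controlled elimination.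

Key step: step 4

Assumption: RuCl[(S,S)-TsDPEN](p-cymene) is taken to give the (4S)-carbinol 9, the enone π-system playing the part of the aryl group of aryl alkyl ketones; if the opposite sense is found, the (R,R)-complex is used in the same step.

**Route**

Step 1
Reactants: 1 trans,trans-muconic acid
Product: 2 dimethyl (2E,4E)-hexa-2,4-dienedioate
Conditions: MeOH, H2SO4 (cat.), reflux
Reagents that add atoms: methanol, CO
Why: Fischer esterification driven by excess methanol should give the soluble diester without touching the E,E-diene.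

Step 2
Reactants: 2 dimethyl (2E,4E)-hexa-2,4-dienedioate
Product: 3 (2E,4E)-hexa-2,4-diene-1,6-diol
Conditions: i-Bu2AlH (4.4 equiv), CH2Cl2, −78 °C → 0 °C; aqueous potassium sodium tartrate
Reagents that add atoms: none
Why: Low-temperature 1,2-reduction of conjugated esters by an aluminium hydride should give the bis-allylic diol and leave the diene geometry intact.

Step 3
Reactants: 3 (2E,4E)-hexa-2,4-diene-1,6-diol
Product: 4 (2E,4E)-hexa-2,4-dienedial
Conditions: MnO2 (activated, excess), CH2Cl2, rt
Reagents that add atoms: none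
Why: Allylic oxidation with MnO2 is selective for allylic alcohols, stops at the aldehyde and should keep the E,E geometry.

Step 4
Reactants: 4 (2E,4E)-hexa-2,4-dienedial; 5 2-(triphenylphosphoranylidene)propanal (2.1 equiv)
Product: 6 (2E,4E,6E,8E)-2,9-dimethyldeca-2,4,6,8-tetraenedial
Conditions: toluene, 70 °C, dark
Reagents that add atoms: none
Why: Each formyl group of 4 adds the formyl-stabilised ylide 5 reversibly, and the anti oxaphosphetane collapses with loss of Ph3PO, so the C9'=C10' and C13=C14 bonds form in one operation as two α-methyl enal termini. The closest known reaction is the two-fold Wittig chain extension of polyene dialdehydes with this same ylide, as used for symmetric carotenoid dials. No ring closes and no stereocentre is created; the only stereochemical element is the E geometry of the two new trisubstituted alkenes, which follows from thermodynamic control in the reversible addition of a stabilised ylide (formyl group trans to the chain). The step must stop after two olefinations, and it should: the new aldehydes are α-branched and more extended in conjugation, hence less electrophilic toward 5 than those of 4, and the limited charge of 5 and the low solubility of 6 reinforce this. The 2E,4E diene of 4 is not affected under these neutral conditions.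

Step 5
Reactants: 6 (2E,4E,6E,8E)-2,9-dimethyldeca-2,4,6,8-tetraenedial (1.5 equiv, excess recovered)
Product: 7 (2E,4E,6E,8E)-2,9-dimethylundeca-2,4,6,8-tetraen-10-ynal
Conditions: THF, −78 °C; Me3SiC(Li)N2 (from Me3SiCHN2 and LiN(i-Pr)2, 1.0 equiv) added slowly; −78 °C → rt
Reagents that add atoms: (trimethylsilyl)diazomethane, C[Si](C)(C)C=[N+]=[N-]
Why: Colvin homologation (1,2-addition, Peterson elimination, loss of N2 and 1,2-hydrogen shift of the alkylidene carbene) turns one formyl group into the terminal alkyne under aprotic conditions that avoid the methanol addition seen with enals under Ohira–Bestmann conditions, and mono-reaction is favoured by the limiting reagent and by the lower electrophilicity of the second formyl group once the first has become an alkoxide.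

Step 6
Reactants: 8 2,6,6-trimethylcyclohex-2-ene-1,4-dione (ketoisophorone)
Product: 9 (4S)-4-hydroxy-2,6,6-trimethylcyclohex-2-en-1-one
Conditions: RuCl[(S,S)-TsDPEN](p-cymene) (1 mol%), HCO2H–Et3N (5:2), CH2Cl2, 25 °C
Reagents that add atoms: none
Why: Noyori-type asymmetric transfer hydrogenation should reduce only the unhindered C4 carbonyl (C1 is shielded by the gem-dimethyl and methyl groups) by outer-sphere hydride and proton transfer, the CH/π contact of the catalyst with the enone setting the C4 stereocentre as S.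

Step 7
Reactants: 9 (4S)-4-hydroxy-2,6,6-trimethylcyclohex-2-en-1-one
Product: 10 (4S)-4-[(tert-butyldimethylsilyl)oxy]-2,6,6-trimethylcyclohex-2-en-1-one
Conditions: t-BuMe2SiCl, imidazole, DMF, rt
Reagents that add atoms: tert-butyldimethylsilyl chloride, CC(C)(C)[Si](C)(C)Cl
Why: Standard imidazole-promoted silylation of a secondary alcohol, mild enough not to deprotonate the γ-position of the enone.

Step 8
Reactants: 10 (4S)-4-[(tert-butyldimethylsilyl)oxy]-2,6,6-trimethylcyclohex-2-en-1-one
Product: 12 (4R)-4-[(tert-butyldimethylsilyl)oxy]-2,6,6-trimethylcyclohex-1-en-1-yl trifluoromethanesulfonate, via lithium enolate 11 (not isolated)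
Conditions: LiBH(s-Bu)3, THF, −78 °C; then PhNTf2, −78 °C → rt
Reagents that add atoms: N-phenylbis(trifluoromethanesulfonimide), O=S(=O)(N(c1ccccc1)S(=O)(=O)C(F)(F)F)C(F)(F)F
Why: Conjugate reduction with enolate trapping (reductive triflation) should deliver hydride to the unsubstituted β-carbon of the hindered enone and fix the resulting regiodefined enolate as the tetrasubstituted enol triflate, the carbinol centre being untouched (its descriptor changes from S to R only because C3 becomes sp3).

Step 9
Reactants: 7 (2E,4E,6E,8E)-2,9-dimethylundeca-2,4,6,8-tetraen-10-ynal; 12 (4R)-4-[(tert-butyldimethylsilyl)oxy]-2,6,6-trimethylcyclohex-1-en-1-yl trifluoromethanesulfonate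
Product: 13 (2E,4E,6E,8E)-11-[(4R)-4-[(tert-butyldimethylsilyl)oxy]-2,6,6-trimethylcyclohex-1-en-1-yl]-2,9-dimethylundeca-2,4,6,8-tetraen-10-ynal
Conditions: Pd(PPh3)4 (5 mol%), CuI (10 mol%), Et3N, DMF, degassed, rt → 40 °C
Reagents that add atoms: none
Why: Sonogashira coupling (oxidative addition of the enol triflate to zerovalent palladium, then transfer of the copper acetylide) should form the C6'–C7' bond while the formyl group, the silyl ether and all alkene geometries stay unchanged.

Step 10
Reactants: 14 furan-2(5H)-one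
Product: 16 3-bromofuran-2(5H)-one, via trans-3,4-dibromodihydrofuran-2(3H)-one 15 (not isolated)
Conditions: Br2, CH2Cl2, 0 °C → rt; then Et3N, 0 °C
Reagents that add atoms: bromine, BrBr
Why: Bromine addition to the enoate alkene followed by base-induced loss of HBr (acidic α-hydrogen, β-bromide as leaving group) is the standard bromination–dehydrobromination route to the α-bromobutenolide.

Step 11
Reactants: 13 (2E,4E,6E,8E)-11-[(4R)-4-[(tert-butyldimethylsilyl)oxy]-2,6,6-trimethylcyclohex-1-en-1-yl]-2,9-dimethylundeca-2,4,6,8-tetraen-10-ynal; 16 3-bromofuran-2(5H)-one (1.5 equiv)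
Product: 19 (5Z)-3-bromo-5-[(2E,4E,6E,8E)-11-[(4R)-4-[(tert-butyldimethylsilyl)oxy]-2,6,6-trimethylcyclohex-1-en-1-yl]-2,9-dimethylundeca-2,4,6,8-tetraen-10-yn-1-ylidene]furan-2(5H)-one, via 3-bromo-2-(tert-butyldimethylsilyloxy)furan 17 (not isolated), via silyl aldol adduct 18 (not isolated)
Conditions: 16, t-BuMe2SiOTf, i-Pr2NEt, CH2Cl2, 0 °C; then 13, −78 °C → 0 °C; then DBU, 0 °C → rt, dark
Reagents that add atoms: none
Why: A one-pot vinylogous Mukaiyama aldol of the silyloxyfuran formed in the flask (attack through C5 of the furan), followed by DBU-induced E1cB loss of silanolate through the furanolate, should give the ylidenebutenolide with the Z geometry that is thermodynamically preferred (chain syn to the ring oxygen, away from the C4 hydrogen), and the two stereocentres of 18 are destroyed in the elimination.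

Step 12
Reactants: 12 (4R)-4-[(tert-butyldimethylsilyl)oxy]-2,6,6-trimethylcyclohex-1-en-1-yl trifluoromethanesulfonate
Product: 20 methyl (4R)-4-[(tert-butyldimethylsilyl)oxy]-2,6,6-trimethylcyclohex-1-ene-1-carboxylate
Conditions: Pd(OAc)2 (cat.), PPh3, CO (1 atm), Et3N, MeOH/DMF, 60 °C
Reagents that add atoms: carbon monoxide, [C-]#[O+]; methanol, CO
Why: Palladium-catalysed alkoxycarbonylation of an enol triflate (oxidative addition, CO insertion, methanolysis of the acylpalladium) is reliable even for tetrasubstituted enol triflates.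

Step 13
Reactants: 20 methyl (4R)-4-[(tert-butyldimethylsilyl)oxy]-2,6,6-trimethylcyclohex-1-ene-1-carboxylate
Product: 21 [(4R)-4-[(tert-butyldimethylsilyl)oxy]-2,6,6-trimethylcyclohex-1-en-1-yl]methanol
Conditions: i-Bu2AlH (2.2 equiv), CH2Cl2, −78 °C → 0 °C
Reagents that add atoms: none
Why: 1,2-Reduction of the conjugated ester by the aluminium hydride should give the allylic alcohol needed for a directed epoxidation.

Step 14
Reactants: 21 [(4R)-4-[(tert-butyldimethylsilyl)oxy]-2,6,6-trimethylcyclohex-1-en-1-yl]methanol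
Product: 22 [(1R,4S,6R)-4-[(tert-butyldimethylsilyl)oxy]-2,2,6-trimethyl-7-oxabicyclo[4.1.0]heptan-1-yl]methanol
Conditions: Ti(OiPr)4 (cat.), D-(−)-diethyl tartrate (cat.), t-BuOOH, 4 Å molecular sieves, CH2Cl2, −20 °C
Reagents that add atoms: tert-butyl hydroperoxide, CC(C)(C)OO
Why: Sharpless asymmetric epoxidation under reagent control by the D-tartrate should deliver oxygen to the alkene face opposite the C4 silyloxy group and so set both epoxide stereocentres (C1 and C6 of the bicycle) at once.

Step 15
Reactants: 22 [(1R,4S,6R)-4-[(tert-butyldimethylsilyl)oxy]-2,2,6-trimethyl-7-oxabicyclo[4.1.0]heptan-1-yl]methanol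
Product: 23 (1S,4S,6R)-4-[(tert-butyldimethylsilyl)oxy]-2,2,6-trimethyl-7-oxabicyclo[4.1.0]heptane-1-carbaldehyde
Conditions: Pr4N[RuO4] (cat.), N-methylmorpholine N-oxide, 4 Å molecular sieves, CH2Cl2, rt
Reagents that add atoms: none
Why: Ley–Griffith oxidation is neutral, so the epoxide should survive, and the aldehyde formed has no α-hydrogen and cannot epimerise.

Step 16
Reactants: 23 (1S,4S,6R)-4-[(tert-butyldimethylsilyl)oxy]-2,2,6-trimethyl-7-oxabicyclo[4.1.0]heptane-1-carbaldehyde
Product: 24 tributyl[(E)-2-[(1S,4S,6R)-4-[(tert-butyldimethylsilyl)oxy]-2,2,6-trimethyl-7-oxabicyclo[4.1.0]heptan-1-yl]ethenyl]stannane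
Conditions: CrCl2, Bu3SnCHBr2, LiI, THF/DMF, rt, dark
Reagents that add atoms: tributyl(dibromomethyl)stannane, CCCC[Sn](CCCC)(CCCC)C(Br)Br
Why: Takai-type stannylolefination (addition of a geminal dichromium carbenoid to the aldehyde and anti elimination) should give the E-alkenylstannane in one step, the quaternary neighbour reinforcing the E preference.

Step 17
Reactants: 19 (5Z)-3-bromo-5-[(2E,4E,6E,8E)-11-[(4R)-4-[(tert-butyldimethylsilyl)oxy]-2,6,6-trimethylcyclohex-1-en-1-yl]-2,9-dimethylundeca-2,4,6,8-tetraen-10-yn-1-ylidene]furan-2(5H)-one; 24 tributyl[(E)-2-[(1S,4S,6R)-4-[(tert-butyldimethylsilyl)oxy]-2,2,6-trimethyl-7-oxabicyclo[4.1.0]heptan-1-yl]ethenyl]stannane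
Product: 25 (5Z)-3-[(E)-2-[(1S,4S,6R)-4-[(tert-butyldimethylsilyl)oxy]-2,2,6-trimethyl-7-oxabicyclo[4.1.0]heptan-1-yl]ethenyl]-5-[(2E,4E,6E,8E)-11-[(4R)-4-[(tert-butyldimethylsilyl)oxy]-2,6,6-trimethylcyclohex-1-en-1-yl]-2,9-dimethylundeca-2,4,6,8-tetraen-10-yn-1-ylidene]furan-2(5H)-one
Conditions: tris(dibenzylideneacetone)dipalladium Pd2(dba)3 (cat.), AsPh3, DMF, 40 °C, dark
Reagents that add atoms: none
Why: Stille coupling (oxidative addition of the C3–Br bond of the butenolide to zerovalent palladium, arsine-accelerated transfer of the alkenyl group from tin, reductive elimination) should form the C8–C9 bond with retention of both alkene geometries under neutral conditions that spare the epoxide, the lactone and the silyl ethers.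

Step 18
Reactants: 25 bis(tert-butyldimethylsilyl) ether of the target
Product: 26 (5Z)-3-[(E)-2-[(1S,4S,6R)-4-hydroxy-2,2,6-trimethyl-7-oxabicyclo[4.1.0]heptan-1-yl]ethenyl]-5-[(2E,4E,6E,8E)-11-[(4R)-4-hydroxy-2,6,6-trimethylcyclohex-1-en-1-yl]-2,9-dimethylundeca-2,4,6,8-tetraen-10-yn-1-ylidene]furan-2(5H)-one (CNP0180336.1)
Conditions: Bu4NF, AcOH (1:1), THF, 0 °C → rt, dark
Reagents that add atoms: none
Why: Fluoride-driven desilylation buffered with acetic acid should free both secondary alcohols without alkoxide attack on the lactone and without the strong acid that would rearrange the vinyl epoxide, and no stereocentre is touched.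

**Compound list**

1 | trans,trans-muconic acid | OC(=O)/C=C/C=C/C(=O)O | starting material
2 | dimethyl (2E,4E)-hexa-2,4-dienedioate | COC(=O)/C=C/C=C/C(=O)OC | intermediate
3 | (2E,4E)-hexa-2,4-diene-1,6-diol | OC/C=C/C=C/CO | intermediate
4 | (2E,4E)-hexa-2,4-dienedial | O=C/C=C/C=C/C=O | intermediate
5 | 2-(triphenylphosphoranylidene)propanal | CC(C=O)=P(c1ccccc1)(c1ccccc1)c1ccccc1 | starting material
6 | (2E,4E,6E,8E)-2,9-dimethyldeca-2,4,6,8-tetraenedial | O=C/C(C)=C/C=C/C=C/C=C(C)/C=O | intermediate
7 | (2E,4E,6E,8E)-2,9-dimethylundeca-2,4,6,8-tetraen-10-ynal | C#C/C(C)=C/C=C/C=C/C=C(C)/C=O | intermediate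
8 | 2,6,6-trimethylcyclohex-2-ene-1,4-dione | CC1=CC(=O)CC(C)(C)C1=O | starting material
9 | (4S)-4-hydroxy-2,6,6-trimethylcyclohex-2-en-1-one | CC1=C[C@@H](O)CC(C)(C)C1=O | intermediate
10 | (4S)-4-[(tert-butyldimethylsilyl)oxy]-2,6,6-trimethylcyclohex-2-en-1-one | CC1=C[C@@H](O[Si](C)(C)C(C)(C)C)CC(C)(C)C1=O | intermediate
11 | lithium (4R)-4-[(tert-butyldimethylsilyl)oxy]-2,6,6-trimethylcyclohex-1-en-1-olate | [Li+].CC1=C([O-])C(C)(C)C[C@H](O[Si](C)(C)C(C)(C)C)C1 | intermediate
12 | (4R)-4-[(tert-butyldimethylsilyl)oxy]-2,6,6-trimethylcyclohex-1-en-1-yl trifluoromethanesulfonate | CC1=C(OS(=O)(=O)C(F)(F)F)C(C)(C)C[C@H](O[Si](C)(C)C(C)(C)C)C1 | intermediate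
13 | (2E,4E,6E,8E)-11-[(4R)-4-[(tert-butyldimethylsilyl)oxy]-2,6,6-trimethylcyclohex-1-en-1-yl]-2,9-dimethylundeca-2,4,6,8-tetraen-10-ynal | CC1=C(C#C/C(C)=C/C=C/C=C/C=C(C)/C=O)C(C)(C)C[C@H](O[Si](C)(C)C(C)(C)C)C1 | intermediate
14 | furan-2(5H)-one | O=C1OCC=C1 | starting material
15 | trans-3,4-dibromodihydrofuran-2(3H)-one (racemic) | O=C1OCC(Br)C1Br | intermediate
16 | 3-bromofuran-2(5H)-one | O=C1OCC=C1Br | intermediate
17 | 3-bromo-2-[(tert-butyldimethylsilyl)oxy]furan | CC(C)(C)[Si](C)(C)Oc1occc1Br | intermediate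
18 | 3-bromo-5-[(2E,4E,6E,8E)-1-[(tert-butyldimethylsilyl)oxy]-11-[(4R)-4-[(tert-butyldimethylsilyl)oxy]-2,6,6-trimethylcyclohex-1-en-1-yl]-2,9-dimethylundeca-2,4,6,8-tetraen-10-yn-1-yl]furan-2(5H)-one (mixture of diastereomers at the two new centres) | CC1=C(C#C/C(C)=C/C=C/C=C/C=C(C)/C(O[Si](C)(C)C(C)(C)C)C2C=C(Br)C(=O)O2)C(C)(C)C[C@H](O[Si](C)(C)C(C)(C)C)C1 | intermediate
19 | (5Z)-3-bromo-5-[(2E,4E,6E,8E)-11-[(4R)-4-[(tert-butyldimethylsilyl)oxy]-2,6,6-trimethylcyclohex-1-en-1-yl]-2,9-dimethylundeca-2,4,6,8-tetraen-10-yn-1-ylidene]furan-2(5H)-one | CC1=C(C#C/C(C)=C/C=C/C=C/C=C(C)/C=C2C=C(Br)C(=O)O/2)C(C)(C)C[C@H](O[Si](C)(C)C(C)(C)C)C1 | intermediate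
20 | methyl (4R)-4-[(tert-butyldimethylsilyl)oxy]-2,6,6-trimethylcyclohex-1-ene-1-carboxylate | CC1=C(C(=O)OC)C(C)(C)C[C@H](O[Si](C)(C)C(C)(C)C)C1 | intermediate
21 | [(4R)-4-[(tert-butyldimethylsilyl)oxy]-2,6,6-trimethylcyclohex-1-en-1-yl]methanol | CC1=C(CO)C(C)(C)C[C@H](O[Si](C)(C)C(C)(C)C)C1 | intermediate
22 | [(1R,4S,6R)-4-[(tert-butyldimethylsilyl)oxy]-2,2,6-trimethyl-7-oxabicyclo[4.1.0]heptan-1-yl]methanol | OC[C@@]12O[C@]1(C)C[C@@H](O[Si](C)(C)C(C)(C)C)CC2(C)C | intermediate
23 | (1S,4S,6R)-4-[(tert-butyldimethylsilyl)oxy]-2,2,6-trimethyl-7-oxabicyclo[4.1.0]heptane-1-carbaldehyde | O=C[C@@]12O[C@]1(C)C[C@@H](O[Si](C)(C)C(C)(C)C)CC2(C)C | intermediate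
24 | tributyl[(E)-2-[(1S,4S,6R)-4-[(tert-butyldimethylsilyl)oxy]-2,2,6-trimethyl-7-oxabicyclo[4.1.0]heptan-1-yl]ethenyl]stannane | CCCC[Sn](CCCC)(CCCC)/C=C/[C@@]12O[C@]1(C)C[C@@H](O[Si](C)(C)C(C)(C)C)CC2(C)C | intermediate
25 | bis(tert-butyldimethylsilyl) ether of the target (full name in step 17) | CC1=C(C#C/C(C)=C/C=C/C=C/C=C(C)/C=C2C=C(/C=C/[C@@]34O[C@]3(C)C[C@@H](O[Si](C)(C)C(C)(C)C)CC4(C)C)C(=O)O/2)C(C)(C)C[C@H](O[Si](C)(C)C(C)(C)C)C1 | intermediate
26 | (5Z)-3-[(E)-2-[(1S,4S,6R)-4-hydroxy-2,2,6-trimethyl-7-oxabicyclo[4.1.0]heptan-1-yl]ethenyl]-5-[(2E,4E,6E,8E)-11-[(4R)-4-hydroxy-2,6,6-trimethylcyclohex-1-en-1-yl]-2,9-dimethylundeca-2,4,6,8-tetraen-10-yn-1-ylidene]furan-2(5H)-one | CC1=C(C#C/C(C)=C/C=C/C=C/C=C(C)/C=C2C=C(/C=C/[C@@]34O[C@]3(C)C[C@@H](O)CC4(C)C)C(=O)O/2)C(C)(C)C[C@H](O)C1 | target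

**Step count and risks**

Total: 18 steps. Longest linear sequence: 10 steps, from ketoisophorone 8 through steps 6, 7, 8, 12, 13, 14, 15, 16, 17 and 18. The chain branch from muconic acid 1 is 9 steps (1, 2, 3, 4, 5, 9, 11, 17, 18).

The three steps most likely to fail, each with a fallback:

Step 5 could suffer from addition of the lithiated diazomethane to both formyl groups and from base-induced decay of the dial during the slow addition, leaving a mixture of dial, enynal and diyne that cannot be recycled. The fallback sets out from 6 and desymmetrises by protection instead of by C–C bond formation. Equilibrium acetalisation with 2,2-dimethylpropane-1,3-diol (0.9 equiv, pyridinium p-toluenesulfonate, toluene) should give (2E,4E,6E,8E)-9-(5,5-dimethyl-1,3-dioxan-2-yl)-2-methyldeca-2,4,6,8-tetraenal F1, with dial and bis-acetal returned to the equilibrium. The single free formyl group is then homologated with an excess of Me3SiC(Li)N2 in THF to 5,5-dimethyl-2-[(2E,4E,6E,8E)-9-methylundeca-2,4,6,8-tetraen-10-yn-2-yl]-1,3-dioxane F2. Mild hydrolysis (oxalic acid on wet silica gel, CH2Cl2) releases the formyl group, and the route is rejoined at 7.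

Step 11 could fail through cationic side reactions of the silyl-triflate-activated polyenal (attack at vinylogous positions, scrambling of alkene geometry, oligomerisation) or through incomplete elimination. The fallback sets out from 16 and builds the ylidene by a Wittig reaction under weakly basic conditions. Radical bromination with N-bromosuccinimide (azobisisobutyronitrile, PhCF3, reflux) should give 3,5-dibromofuran-2(5H)-one F3, and triphenylphosphine in toluene should convert it into (4-bromo-5-oxo-2,5-dihydrofuran-2-yl)triphenylphosphonium bromide F4. Treating F4 with Et3N in CH2Cl2 in the presence of aldehyde 13 forms the furanolate ylide, which olefinates the formyl group; any E isomer is converged to Z with a trace of I2, and the route is rejoined at 19.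

Step 16 could fail through reductive opening of the epoxide next to the carbonyl by divalent chromium, competing with a slow addition to the neopentyl-type aldehyde. The fallback sets out from 23 and avoids chromium. Homologation with dimethyl (1-diazo-2-oxopropyl)phosphonate and K2CO3 in MeOH (the aldehyde has no α-hydrogen and no conjugated alkene) should give (1R,4S,6R)-4-[(tert-butyldimethylsilyl)oxy]-1-ethynyl-2,2,6-trimethyl-7-oxabicyclo[4.1.0]heptane F5. Palladium-catalysed syn hydrostannation (Bu3SnH, PdCl2(PPh3)2 cat., THF, 0 °C) places tin on the terminal carbon of the hindered alkyne, and the route is rejoined at 24.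

**Further compounds**

F1 | step 5 | (2E,4E,6E,8E)-9-(5,5-dimethyl-1,3-dioxan-2-yl)-2-methyldeca-2,4,6,8-tetraenal | O=C/C(C)=C/C=C/C=C/C=C(C)/C1OCC(C)(C)CO1
F2 | step 5 | 5,5-dimethyl-2-[(2E,4E,6E,8E)-9-methylundeca-2,4,6,8-tetraen-10-yn-2-yl]-1,3-dioxane | C#C/C(C)=C/C=C/C=C/C=C(C)/C1OCC(C)(C)CO1
F3 | step 11 | 3,5-dibromofuran-2(5H)-one (racemic) | O=C1OC(Br)C=C1Br
F4 | step 11 | (4-bromo-5-oxo-2,5-dihydrofuran-2-yl)triphenylphosphonium bromide | [Br-].O=C1OC(C=C1Br)[P+](c1ccccc1)(c1ccccc1)c1ccccc1
F5 | step 16 | (1R,4S,6R)-4-[(tert-butyldimethylsilyl)oxy]-1-ethynyl-2,2,6-trimethyl-7-oxabicyclo[4.1.0]heptane | C#C[C@@]12O[C@]1(C)C[C@@H](O[Si](C)(C)C(C)(C)C)CC2(C)C
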